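**Retrosynthetic overview**
Hopeafuran ⇐ its penta-O-benzyl ether ⇐ trans alcohol (Dess–Martin oxidation) ⇐ achiral pentacyclic alkene with CH=C(aryl) in ring C; monoisopinocampheylborane (IpcBH2) hydroboration of that alkene sets the single methine centre.
Feature used: benzofuran C3 belongs to both the furan (ring B) and the seven-membered carbocycle (ring C). A C3a–C3 bond made on an alkyne tethered to ring A through C4 therefore closes ring C, while the ring A phenol oxygen closes O1–C2 of ring B.
Both bonds come from one intramolecular Larock annulation of a (Z)-triarylethene that carries an ortho-iodophenol (ring A) and an ortho-alkynyl resorcinol ring (ring D).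
The (Z)-triarylethene ⇐ Horner–Wadsworth–Emmons union of 2-iodo-3,5-bis(methoxymethoxy)benzaldehyde with a diarylmethylphosphonate; the phosphonate ⇐ 5-bromoresorcinol (benzylation, Vilsmeier–Haack, Grignard, phosphonylation, Sonogashira).
Ring order: rings A, D and the pendant 4-oxyphenyl rings E (on the methine carbon) and F (on furan C2) are bought; rings B and C form together in the key step; the stereocentre is set afterwards.

Key step: step 10

Remark on the chemistry: the methine carbon of the given structure is read as (S); the facial sense of IpcBH2 is carried over from 1-arylcycloalkenes, so the reagent made from (+)-α-pinene is taken; both ring A phenols are carried as MOM ethers and the spare one is benzylated after the annulation, which avoids any need to tell the two ring A oxygens apart.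

**Route**

Step 1
Reactants: 1 3,5-dihydroxybenzaldehyde
Product: 2 3,5-bis(methoxymethoxy)benzaldehyde
Conditions: MOMCl (2.5 equiv), i-Pr2NEt (3 equiv), CH2Cl2, 0 °C to rt
Reagents that add atoms: chloromethyl methyl ether, COCCl
Why: Williamson-type O-alkylation of both phenols with the reactive α-chloro ether gives acetals that survive base and the olefination and later fall off under mild acid without touching benzyl ethers.

Step 2
Reactants: 2 3,5-bis(methoxymethoxy)benzaldehyde
Product: 3 2-iodo-3,5-bis(methoxymethoxy)benzaldehyde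
Conditions: NIS (1.05 equiv), CF3CO2H (0.2 equiv), MeCN, 0 °C to rt, dark
Reagents that add atoms: N-iodosuccinimide, O=C1CCC(=O)N1I
Why: Electrophilic aromatic iodination should enter at C2 (ortho to one alkoxy group, para to the other) and not at the more crowded C4 between the two alkoxy groups, as 3,5-dialkoxybenzaldehydes are known to do.

Step 3
Reactants: 4 5-bromoresorcinol
Product: 5 1,3-bis(benzyloxy)-5-bromobenzene
Conditions: BnBr (2.3 equiv), K2CO3, DMF, 60 °C
Reagents that add atoms: benzyl bromide, BrCc1ccccc1
Why: Williamson ether synthesis on both phenols installs the benzyl ethers that stay until the last step.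

Step 4
Reactants: 5 1,3-bis(benzyloxy)-5-bromobenzene
Product: 7 2,4-bis(benzyloxy)-6-bromobenzaldehyde, via aryl iminium chloride 6 (not isolated)
Conditions: POCl3 (2 equiv), DMF, 0 to 90 °C; then ice-water
Reagents that add atoms: N,N-dimethylformamide, CN(C)C=O; water, O
Why: Vilsmeier–Haack formylation should go to the position ortho to bromine and para to an alkoxy group, as 1-bromo-3,5-dialkoxybenzenes do, and hydrolysis of the iminium salt gives the aldehyde.

Step 5
Reactants: 7 2,4-bis(benzyloxy)-6-bromobenzaldehyde; 8 1-(benzyloxy)-4-bromobenzene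
Product: 10 [2,4-bis(benzyloxy)-6-bromophenyl][4-(benzyloxy)phenyl]methanol (racemic), via [4-(benzyloxy)phenyl]magnesium bromide 9 (not isolated)
Conditions: 8, Mg, THF, reflux; then 7, 0 °C to rt; aq. NH4Cl
Reagents that add atoms: none
Why: Grignard addition to the aldehyde is fast at 0 °C while the aryl bromide of 7 does not exchange with an arylmagnesium halide, and the new carbinol centre is racemic and is destroyed in step 8.

Step 6
Reactants: 10 [2,4-bis(benzyloxy)-6-bromophenyl][4-(benzyloxy)phenyl]methanol
Product: 11 diethyl {[2,4-bis(benzyloxy)-6-bromophenyl][4-(benzyloxy)phenyl]methyl}phosphonate (racemic)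
Conditions: P(OEt)3 (3 equiv), ZnI2 (1.5 equiv), toluene, 110 °C
Reagents that add atoms: triethyl phosphite, CCOP(OCC)OCC
Why: ZnI2-mediated Michaelis–Arbuzov-type phosphonylation of a benzylic alcohol should be easy here because the diaryl cation is stabilised by three alkoxy groups, is captured by the phosphite and is dealkylated by iodide.

Step 7
Reactants: 11 diethyl {[2,4-bis(benzyloxy)-6-bromophenyl][4-(benzyloxy)phenyl]methyl}phosphonate; 12 1-(benzyloxy)-4-ethynylbenzene
Product: 13 diethyl {[2,4-bis(benzyloxy)-6-{[4-(benzyloxy)phenyl]ethynyl}phenyl][4-(benzyloxy)phenyl]methyl}phosphonate (racemic)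
Conditions: PdCl2(MeCN)2 (3 mol %), XPhos (9 mol %), Cs2CO3 (2.5 equiv), MeCN, 80 °C
Reagents that add atoms: none
Why: Copper-free Sonogashira coupling with a bulky biarylphosphine copes with the ortho-branched aryl bromide, and it is run here because no palladium coupling is possible once the aryl iodide of ring A is in the molecule.

Step 8
Reactants: 13 the alkynyl diarylmethylphosphonate; 3 2-iodo-3,5-bis(methoxymethoxy)benzaldehyde
Product: 14 (Z)-1-[2-iodo-3,5-bis(methoxymethoxy)phenyl]-2-[4-(benzyloxy)phenyl]-2-[2,4-bis(benzyloxy)-6-{[4-(benzyloxy)phenyl]ethynyl}phenyl]ethene (iodoaryl ring A cis to alkynyl ring D)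
Conditions: KOtBu (1.2 equiv) added to 13 and 3, THF, −20 °C to rt; chromatography
Reagents that add atoms: none
Why: Horner–Wadsworth–Emmons olefination tolerates the aryl iodide, and ring A should end trans to the coplanar, conjugating ring E and cis to the twisted, doubly ortho-substituted ring D, as the aldehyde substituent ends trans to the conjugating group in olefinations with α-substituted phosphonates; any E isomer is removed on silica.

Step 9
Reactants: 14 the (Z)-triarylethene bis-MOM ether
Product: 15 5-{(Z)-2-[4-(benzyloxy)phenyl]-2-[2,4-bis(benzyloxy)-6-{[4-(benzyloxy)phenyl]ethynyl}phenyl]ethenyl}-4-iodobenzene-1,3-diol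
Conditions: HCl (3 M aq.), MeOH/THF, 45 °C, dim light
Reagents that add atoms: none
Why: Acid-catalysed acetal exchange with methanol removes both MOM groups and leaves benzyl ethers, aryl iodide, alkyne and alkene untouched, which frees the phenol ortho to iodine.

Step 10
Reactants: 15 the (Z)-triarylethene iodoresorcinol
Product: 16 tetrabenzyl pentacyclic alkene phenol (hopeafuran skeleton with CH=C(ring E) in place of C(=O)–CH(ring E); free OH at benzofuran C6; benzyl ethers on rings D, E and F)
Conditions: Pd(OAc)2 (10 mol %), LiCl (1 equiv), K2CO3 (4 equiv), degassed DMF (0.01 M), 100 °C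
Reagents that add atoms: none
Why: This is a Larock heteroannulation run intramolecularly: zerovalent palladium formed from Pd(OAc)2 inserts into the C3a–I bond of ring A, the arylpalladium adds syn across the tethered diarylalkyne so that C3a bonds to the alkyne carbon on ring D and palladium ends on the carbon bearing ring F, cis to C3a, and the neighbouring phenoxide then binds palladium in a six-membered oxapalladacycle that closes O1–C2 by C–O reductive elimination. The closest known reactions are the Larock synthesis of 2,3-disubstituted benzofurans from ortho-iodophenols and internal alkynes and its intramolecular form that bridges C3 and C4 of indoles. Ring C closes in the 7-exo-dig mode at the carbopalladation stage, and ring B closes by reductive elimination from the palladacycle (formally a 5-endo closure of oxygen onto the former alkyne). No stereocentre is formed, since the product is an achiral alkene. The step needs the insertion to put C3a on the ring D alkyne carbon and to stay intramolecular: the tether secures the first, because the other orientation would need an eight-membered endo closure, and the Z alkene, which holds the C–I bond next to the alkyne, together with high dilution secures the second. The second ring A phenoxide is a spectator, because only the oxygen ortho to palladium can reach the vinylpalladium carbon.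

Step 11
Reactants: 16 tetrabenzyl pentacyclic alkene phenol
Product: 17 pentabenzyl pentacyclic alkene (16 with a benzyl ether at benzofuran C6)
Conditions: BnBr (1.3 equiv), K2CO3, DMF, rt
Reagents that add atoms: benzyl bromide, BrCc1ccccc1
Why: Williamson etherification of the one remaining phenol is unambiguous and gives a substrate without acidic or oxidisable OH groups for hydroboration and oxidation.

Step 12
Reactants: 17 pentabenzyl pentacyclic alkene
Product: 19 trans alcohol (17 with H added at the ring E-bearing carbon and OH at the ring C carbon next to ring A; carbinol carbon R, methine carbon S), via B-isopinocampheyl alkylborane 18 (not isolated)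
Conditions: IpcBH2 made from (+)-α-pinene (2.5 equiv), THF, −25 °C to rt; then NaOH (3 M), H2O2 (30 %), 0 °C to rt
Reagents that add atoms: hydrogen peroxide, OO
Why: Asymmetric hydroboration–oxidation adds boron to the less substituted CH carbon and hydrogen syn to the diaryl carbon; the (1R,2S,3R,5R)-isopinocampheyl reagent should choose the alkene face as it does with 1-arylcycloalkenes, which sets the (S)-methine centre, and oxidation with retention gives the (R)-carbinol trans to ring E.

Step 13
Reactants: 19 trans alcohol
Product: 20 penta-O-benzylhopeafuran (methine carbon S)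
Conditions: Dess–Martin periodinane (1.5 equiv), NaHCO3 (5 equiv), CH2Cl2, 0 °C to rt
Reagents that add atoms: none
Why: Dess–Martin oxidation under buffered, non-basic conditions gives the ketone and should leave the enolisable, doubly benzylic methine centre untouched.

Step 14
Reactants: 20 penta-O-benzylhopeafuran
Product: 21 hopeafuran
Conditions: H2 (1 atm), Pd/C (10 %), EtOAc/MeOH, rt
Reagents that add atoms: none
Why: Hydrogenolysis of the five aryl benzyl ethers over Pd/C is neutral, so the α-aryl ketone centre should keep its configuration, and the hindered diaryl ketone and the tetrasubstituted furan double bond should be reduced far more slowly than the benzyl ethers are cleaved.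

**Compound list**
1 | 3,5-dihydroxybenzaldehyde | O=Cc1cc(O)cc(O)c1 | starting material
2 | 3,5-bis(methoxymethoxy)benzaldehyde | O=Cc1cc(OCOC)cc(OCOC)c1 | intermediate
3 | 2-iodo-3,5-bis(methoxymethoxy)benzaldehyde | O=Cc1cc(OCOC)cc(OCOC)c1I | intermediate
4 | 5-bromoresorcinol | Oc1cc(O)cc(Br)c1 | starting material
5 | 1,3-bis(benzyloxy)-5-bromobenzene | Brc1cc(OCc2ccccc2)cc(OCc2ccccc2)c1 | intermediate
6 | {[2,4-bis(benzyloxy)-6-bromophenyl]methylidene}dimethyliminium chloride | C[N+](C)=Cc1c(Br)cc(OCc2ccccc2)cc1OCc1ccccc1.[Cl-] | intermediate (not isolated)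
7 | 2,4-bis(benzyloxy)-6-bromobenzaldehyde | O=Cc1c(Br)cc(OCc2ccccc2)cc1OCc1ccccc1 | intermediate
8 | 1-(benzyloxy)-4-bromobenzene | Brc1ccc(OCc2ccccc2)cc1 | starting material
9 | [4-(benzyloxy)phenyl]magnesium bromide | Br[Mg]c1ccc(OCc2ccccc2)cc1 | intermediate (not isolated)
10 | [2,4-bis(benzyloxy)-6-bromophenyl][4-(benzyloxy)phenyl]methanol (racemic) | OC(c1ccc(OCc2ccccc2)cc1)c1c(Br)cc(OCc2ccccc2)cc1OCc1ccccc1 | intermediate
11 | diethyl {[2,4-bis(benzyloxy)-6-bromophenyl][4-(benzyloxy)phenyl]methyl}phosphonate (racemic) | CCOP(=O)(OCC)C(c1ccc(OCc2ccccc2)cc1)c1c(Br)cc(OCc2ccccc2)cc1OCc1ccccc1 | intermediate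
12 | 1-(benzyloxy)-4-ethynylbenzene | C#Cc1ccc(OCc2ccccc2)cc1 | starting material
13 | diethyl {[2,4-bis(benzyloxy)-6-{[4-(benzyloxy)phenyl]ethynyl}phenyl][4-(benzyloxy)phenyl]methyl}phosphonate (racemic) | CCOP(=O)(OCC)C(c1ccc(OCc2ccccc2)cc1)c1c(C#Cc2ccc(OCc3ccccc3)cc2)cc(OCc2ccccc2)cc1OCc1ccccc1 | intermediate
14 | (Z)-triarylethene bis-MOM ether (ring A cis to ring D) | COCOc1cc(OCOC)cc(/C=C(/c2ccc(OCc3ccccc3)cc2)c2c(C#Cc3ccc(OCc4ccccc4)cc3)cc(OCc3ccccc3)cc2OCc2ccccc2)c1I | intermediate
15 | (Z)-triarylethene iodoresorcinol (annulation precursor) | Oc1cc(O)cc(/C=C(/c2ccc(OCc3ccccc3)cc2)c2c(C#Cc3ccc(OCc4ccccc4)cc3)cc(OCc3ccccc3)cc2OCc2ccccc2)c1I | intermediate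
16 | tetrabenzyl pentacyclic alkene phenol | C1(c2ccc(OCc3ccccc3)cc2)=Cc2cc(O)cc3oc(-c4ccc(OCc5ccccc5)cc4)c(c23)-c2cc(OCc3ccccc3)cc(OCc3ccccc3)c21 | intermediate
17 | pentabenzyl pentacyclic alkene | C1(c2ccc(OCc3ccccc3)cc2)=Cc2cc(OCc3ccccc3)cc3oc(-c4ccc(OCc5ccccc5)cc4)c(c23)-c2cc(OCc3ccccc3)cc(OCc3ccccc3)c21 | intermediate
18 | B-isopinocampheyl alkylborane (boron on the ring C carbon next to ring A, syn to the new methine hydrogen) | C[C@H]6[C@H](B[C@H]1c2cc(OCc3ccccc3)cc3oc(-c4ccc(OCc5ccccc5)cc4)c(c23)-c2cc(OCc3ccccc3)cc(OCc3ccccc3)c2[C@@H]1c1ccc(OCc2ccccc2)cc1)C[C@@H]7C[C@H]6C7(C)C | intermediate (not isolated)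
19 | trans alcohol (carbinol R, methine S) | O[C@H]1c2cc(OCc3ccccc3)cc3oc(-c4ccc(OCc5ccccc5)cc4)c(c23)-c2cc(OCc3ccccc3)cc(OCc3ccccc3)c2[C@@H]1c1ccc(OCc2ccccc2)cc1 | intermediate
20 | penta-O-benzylhopeafuran (methine S) | O=C1c2cc(OCc3ccccc3)cc3oc(-c4ccc(OCc5ccccc5)cc4)c(c23)-c2cc(OCc3ccccc3)cc(OCc3ccccc3)c2[C@@H]1c1ccc(OCc2ccccc2)cc1 | intermediate
21 | hopeafuran | O=C1c2cc(O)cc3oc(-c4ccc(O)cc4)c(c23)-c2cc(O)cc(O)c2[C@@H]1c1ccc(O)cc1 | target

**Count**
Total steps: 14. Longest linear sequence: 12 steps (steps 3 to 14, from 5-bromoresorcinol).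

**Steps most likely to fail**

Step 10. What may go wrong: intermolecular alkyne insertion (oligomerisation) or reductive loss of iodine may outrun the seven-membered carbopalladation. The fallback forms ring B first and closes ring C last by an intramolecular Horner–Wadsworth–Emmons reaction, in which the ring can hold only the cis alkene. It sets out from 3, 12 and 11 and comes back to the route at 17.
- HCl in MeOH removes both MOM groups of 3 to give 2-iodo-3,5-dihydroxybenzaldehyde F1.
- Tandem Sonogashira coupling and 5-endo cyclisation of F1 with 12 (PdCl2(PPh3)2, CuI, Et3N, DMF, 60 °C) gives 2-[4-(benzyloxy)phenyl]-6-hydroxybenzofuran-4-carbaldehyde F2.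
- BnBr and K2CO3 give the 6-benzyl ether F3.
- NBS in DMF at 0 °C brominates furan C3 to give the 3-bromobenzofuran aldehyde F4.
- Miyaura borylation of 11 (B2pin2, PdCl2(dppf), KOAc, dioxane, 90 °C) gives the pinacol boronate F5.
- Suzuki coupling of F4 with F5 (Pd(OAc)2, SPhos, K3PO4, toluene/H2O, 90 °C) gives the 3-arylbenzofuran aldehyde phosphonate F6.
- KOtBu in dilute THF closes ring C of F6 to give 17.

Step 12. What may go wrong: hydroboration of the crowded, fully conjugated triaryl alkene may be slow enough for the reagent to lose α-pinene, or facial selectivity may be poor because the tub-shaped ring C offers a convex and a concave face that compete with reagent control. The fallback is racemic hydroboration followed by resolution through diastereomeric esters. It sets out from 17 and comes back at 19.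
- BH3·THF and then NaOH/H2O2 give 19 together with its enantiomer, the ent-alcohol F7.
- Esterification of the mixture with (S)-naproxen (EDC·HCl, DMAP, CH2Cl2) gives the naproxen ester of 19 F8 and the naproxen ester of the ent-alcohol F9, which are separated on silica or by crystallisation.
- LiOH in THF/MeOH/H2O cleaves F8 to 19; the configuration is assigned on F8 before the material is carried on.

Step 8. What may go wrong: the oxaphosphetane may form with ring A anti to the bulkier ring D, so that the E alkene becomes the main product. The fallback replaces kinetic control by thermodynamic control of the alkene geometry. It sets out from 13 and 3 through the E alkene F10 and comes back at 14.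
- The E isomer of 14 F10 is separated and equilibrated with catalytic I2 in toluene under visible light (reversible addition of iodine atoms to the alkene).
- This should favour 14, in which rings A and E keep a coplanar trans-stilbene unit while the twisted ring D sits cis to ring A.
- 14 is separated and F10 is recycled.

**Further compounds**
F1 | step 10 | 2-iodo-3,5-dihydroxybenzaldehyde | O=Cc1cc(O)cc(O)c1I
F2 | step 10 | 2-[4-(benzyloxy)phenyl]-6-hydroxybenzofuran-4-carbaldehyde | O=Cc1cc(O)cc2oc(-c3ccc(OCc4ccccc4)cc3)cc12
F3 | step 10 | 6-(benzyloxy)-2-[4-(benzyloxy)phenyl]benzofuran-4-carbaldehyde | O=Cc1cc(OCc2ccccc2)cc2oc(-c3ccc(OCc4ccccc4)cc3)cc12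
F4 | step 10 | 6-(benzyloxy)-2-[4-(benzyloxy)phenyl]-3-bromobenzofuran-4-carbaldehyde | O=Cc1cc(OCc2ccccc2)cc2oc(-c3ccc(OCc4ccccc4)cc3)c(Br)c12
F5 | step 10 | diethyl {[2,4-bis(benzyloxy)-6-(4,4,5,5-tetramethyl-1,3,2-dioxaborolan-2-yl)phenyl][4-(benzyloxy)phenyl]methyl}phosphonate | CCOP(=O)(OCC)C(c1ccc(OCc2ccccc2)cc1)c1c(B2OC(C)(C)C(C)(C)O2)cc(OCc2ccccc2)cc1OCc1ccccc1
F6 | step 10 | diethyl {[2,4-bis(benzyloxy)-6-{6-(benzyloxy)-2-[4-(benzyloxy)phenyl]-4-formylbenzofuran-3-yl}phenyl][4-(benzyloxy)phenyl]methyl}phosphonate | CCOP(=O)(OCC)C(c1ccc(OCc2ccccc2)cc1)c1c(-c2c(-c3ccc(OCc4ccccc4)cc3)oc3cc(OCc4ccccc4)cc(C=O)c23)cc(OCc2ccccc2)cc1OCc1ccccc1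
F7 | step 12 | ent-alcohol (enantiomer of 19; carbinol S, methine R) | O[C@@H]1c2cc(OCc3ccccc3)cc3oc(-c4ccc(OCc5ccccc5)cc4)c(c23)-c2cc(OCc3ccccc3)cc(OCc3ccccc3)c2[C@H]1c1ccc(OCc2ccccc2)cc1
F8 | step 12 | (S)-naproxen ester of 19 | COc1ccc2cc(ccc2c1)[C@H](C)C(=O)O[C@H]1c2cc(OCc3ccccc3)cc3oc(-c4ccc(OCc5ccccc5)cc4)c(c23)-c2cc(OCc3ccccc3)cc(OCc3ccccc3)c2[C@@H]1c1ccc(OCc2ccccc2)cc1
F9 | step 12 | (S)-naproxen ester of the ent-alcohol | COc1ccc2cc(ccc2c1)[C@H](C)C(=O)O[C@@H]1c2cc(OCc3ccccc3)cc3oc(-c4ccc(OCc5ccccc5)cc4)c(c23)-c2cc(OCc3ccccc3)cc(OCc3ccccc3)c2[C@H]1c1ccc(OCc2ccccc2)cc1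
F10 | step 8 | E isomer of 14 (ring A cis to ring E) | COCOc1cc(OCOC)cc(/C=C(\c2ccc(OCc3ccccc3)cc2)c2c(C#Cc3ccc(OCc4ccccc4)cc3)cc(OCc3ccccc3)cc2OCc2ccccc2)c1I
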